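**Plan** (ring A: C1 prenyl, C2 O-acyl, C3 H, C4 and C5 CH2OH, C6 OH; ring B: the orsellinate)
Retrosynthesis first cuts the aryl ester bond at C2–O, then opens ring A across C1–C6 and C2–C3 (C5–C6 is broken and re-formed in the same event).
The enabling feature is that ring A is a resorcinol (O at C2 and C6) with a single carbon substituent, the C1 prenyl, between the two oxygens; this maps onto a siloxyalkyne (C1, C2) and a cyclobutenone (C6 carbonyl, C3, C4, C5).
Forward: cyclobutenone 10 is built from MOM-protected 3-hydroxypropanoate, ethoxyacetylene and a hydroxymethyl-lithium equivalent; alkyne 14 comes from ethyl 4-methylpent-3-enoate through its ynolate.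
Thermal benzannulation of 10 with 14 closes ring A, the only ring made, with C6–OH free and C2–O silylated; C6–OH is then capped, C2–O unmasked and acylated with protected ring B acid, and all acetals are removed together.
Stereochemistry: the target is achiral; the racemic sp3 centre of 10 vanishes on aromatisation, and the only selectivity to secure is the ring A regiochemistry, which the polarity of the siloxyalkyne sets.

Key step: step 6

Remark on the chemistry: ethyl 4-methylpent-3-enoate, tributyl[(methoxymethoxy)methyl]stannane and ethoxyacetylene (hexane solution) are taken as catalogue items; in the ynolate route the ester carbonyl carbon becomes the oxygen-bearing alkyne carbon and CH2Br2 supplies the other, so the ester must carry the prenyl group directly on its carbonyl carbon.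

Step 1
Reactants: 1 methyl 3-hydroxypropanoate
Product: 2 methyl 3-(methoxymethoxy)propanoate
Conditions: MOMCl, i-Pr2NEt, CH2Cl2, 0 °C to rt
Reagents that add atoms: chloromethyl methyl ether, COCCl
Why: Williamson-type O-alkylation of the primary alcohol with the chloromethyl ether under amine base should give the MOM acetal while the methyl ester stays untouched.

Step 2
Reactants: 2 methyl 3-(methoxymethoxy)propanoate
Product: 3 sodium 3-(methoxymethoxy)propanoate
Conditions: NaOH (1.0 equiv), MeOH–H2O, 0 °C to rt; evaporate, dry by toluene azeotrope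
Reagents that add atoms: sodium hydroxide, [Na+].[OH-]
Why: Ester saponification with one equivalent of hydroxide should deliver the dry carboxylate salt directly, because attack at the ester carbonyl is faster than β-elimination of the alkoxide and the MOM acetal is stable to base.

Step 3
Reactants: 3 sodium 3-(methoxymethoxy)propanoate; 4 ethoxyacetylene
Product: 7 rac-3-ethoxy-4-[(methoxymethoxy)methyl]cyclobut-2-en-1-one, via acid chloride 5 (not isolated), via alkylketene 6 (not isolated)
Conditions: (COCl)2 (1.0 equiv), cat. DMF, CH2Cl2, 0 °C; then added slowly to 4 (2 equiv) and Et3N, Et2O, 0 °C to rt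
Reagents that add atoms: none
Why: The carboxylate salt and oxalyl chloride give acid chloride 5 without free HCl, Et3N dehydrochlorinates it to ketene 6, and the nucleophilic ynol ether traps the ketene as it forms in a ketene–alkyne [2+2] cycloaddition whose polarity (terminal alkyne carbon to the ketene carbonyl carbon) puts ethoxy at C3; the new sp3 centre C4 forms as a racemate and is erased in step 6.

Step 4
Reactants: 7 rac-3-ethoxy-4-[(methoxymethoxy)methyl]cyclobut-2-en-1-one; 8 tributyl[(methoxymethoxy)methyl]stannane
Product: 10 rac-3,4-bis[(methoxymethoxy)methyl]cyclobut-2-en-1-one, via carbinol 9 (not isolated)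
Conditions: 8, n-BuLi, THF, −78 °C; then 7, −78 °C; then 1 M aq HCl, THF, 0 °C, short contact
Reagents that add atoms: water, O
Why: Tin–lithium exchange gives the α-alkoxymethyllithium, which adds 1,2 to the vinylogous ester carbonyl, and dilute acid then ionises the tertiary allylic carbinol 9 and hydrolyses the enol ether (Stork–Danheiser-type 1,3-carbonyl transposition), which should leave both MOM ethers intact at this acidity and contact time.

Step 5
Reactants: 11 ethyl 4-methylpent-3-enoate
Product: 14 triisopropyl[(5-methylhex-4-en-1-yn-1-yl)oxy]silane, via dibromoenolate 12 (not isolated), via lithium ynolate 13 (not isolated)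
Conditions: CH2Br2, lithium 2,2,6,6-tetramethylpiperidide (LiTMP), THF, −78 °C; n-BuLi, −78 to 20 °C; then i-Pr3SiCl, −78 to 0 °C
Reagents that add atoms: dibromomethane, BrCBr; chlorotriisopropylsilane, CC(C)[Si](Cl)(C(C)C)C(C)C
Why: This is Kowalski ester homologation chemistry stopped at the ynolate: LiCHBr2 adds to the ester, the dibromoketone is held as enolate 12, bromine–lithium exchange triggers 1,2-migration of the prenyl group to ynolate 13, and the bulky silyl chloride should react at oxygen to give the siloxyalkyne.

Step 6
Reactants: 10 rac-3,4-bis[(methoxymethoxy)methyl]cyclobut-2-en-1-one; 14 triisopropyl[(5-methylhex-4-en-1-yn-1-yl)oxy]silane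
Product: 19 5,6-bis[(methoxymethoxy)methyl]-2-(3-methylbut-2-en-1-yl)-3-[(triisopropylsilyl)oxy]phenol, via vinylketene 15 (not isolated), via vinylcyclobutenone 16 (not isolated), via dienylketene 17 (not isolated), via cyclohexadienone 18 (not isolated)
Conditions: 14 (1.3 equiv), degassed PhMe, 80 °C, then 110 °C
Reagents that add atoms: none
Why: Heating opens 10 by four-electron electrocyclic cleavage of the C5–C6 bond to vinylketene 15; its C6=C3 ketene bond adds the siloxyalkyne in a [2+2] cycloaddition (new C1–C6 and C2–C3 bonds) to give vinylcyclobutenone 16, which opens again (C3–C6 cleaved) to dienylketene 17, and this closes to cyclohexadienone 18 and tautomerises to phenol 19. The closest known reaction is the Danheiser benzannulation of cyclobutenones with triisopropylsiloxyalkynes, which gives resorcinol monosilyl ethers. Ring A is closed by a thermal six-electron disrotatory electrocyclisation of 17 that re-forms the C5–C6 bond. No stereocentre is created in 19, and the racemic sp3 carbon C5 of 10 and 18 becomes aromatic. The step needs regiocontrol in the [2+2] event, and the polarisation of the siloxyalkyne secures it: its nucleophilic prenyl-bearing carbon bonds to the ketene carbonyl carbon C6, so prenyl arrives at C1 between the two oxygens and the silyloxy group at C2. Chemoselectivity follows from the same polarity, since the electron-rich alkyne is a far better ketenophile than the isolated prenyl alkene, and the slight excess of 14 should keep the vinylketene from acylating the product phenol.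

Step 7
Reactants: 20 orsellinic acid
Product: 21 methoxymethyl 2,4-bis(methoxymethoxy)-6-methylbenzoate
Conditions: NaH (3.3 equiv), MOMCl (3.5 equiv), DMF, 0 °C to rt
Reagents that add atoms: chloromethyl methyl ether, COCCl
Why: Exhaustive Williamson-type alkylation of the carboxylate and both phenoxides should occur, NaH being strong enough to break the hydrogen bond of the ortho hydroxyl.

Step 8
Reactants: 21 methoxymethyl 2,4-bis(methoxymethoxy)-6-methylbenzoate
Product: 22 2,4-bis(methoxymethoxy)-6-methylbenzoic acid
Conditions: NaOH, THF–MeOH–H2O, 40 °C; then cold dilute HCl to pH 3, rapid extraction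
Reagents that add atoms: sodium hydroxide, [Na+].[OH-]
Why: Chemoselective saponification is expected because the methoxymethyl ester is an acyloxymethyl acetal that hydroxide cleaves readily, whereas aryl MOM ethers are inert to base and should survive the brief cold acidification.

Step 9
Reactants: 19 5,6-bis[(methoxymethoxy)methyl]-2-(3-methylbut-2-en-1-yl)-3-[(triisopropylsilyl)oxy]phenol
Product: 23 triisopropyl{3-(methoxymethoxy)-4,5-bis[(methoxymethoxy)methyl]-2-(3-methylbut-2-en-1-yl)phenoxy}silane
Conditions: NaH, MOMCl, THF–DMF, 0 °C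
Reagents that add atoms: chloromethyl methyl ether, COCCl
Why: Williamson-type protection of the hindered C6 phenoxide should proceed while the bulky aryl silyl ether at C2 resists the short exposure to base, so the two ring A oxygens stay differentiated.

Step 10
Reactants: 23 triisopropyl{3-(methoxymethoxy)-4,5-bis[(methoxymethoxy)methyl]-2-(3-methylbut-2-en-1-yl)phenoxy}silane
Product: 24 3-(methoxymethoxy)-4,5-bis[(methoxymethoxy)methyl]-2-(3-methylbut-2-en-1-yl)phenol
Conditions: Bu4NF (1.1 equiv), THF, 0 °C
Reagents that add atoms: none
Why: Fluoride-induced desilylation, driven by the strong Si–F bond, should remove the only silyl group while MOM ethers and the prenyl alkene are inert.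

Step 11
Reactants: 24 3-(methoxymethoxy)-4,5-bis[(methoxymethoxy)methyl]-2-(3-methylbut-2-en-1-yl)phenol; 22 2,4-bis(methoxymethoxy)-6-methylbenzoic acid
Product: 25 3-(methoxymethoxy)-4,5-bis[(methoxymethoxy)methyl]-2-(3-methylbut-2-en-1-yl)phenyl 2,4-bis(methoxymethoxy)-6-methylbenzoate
Conditions: DCC, DMAP, CH2Cl2, 0 °C to rt
Reagents that add atoms: none
Why: In this Steglich esterification the O-acylisourea of the di-ortho-substituted acid is relayed through the N-acylpyridinium ion to the C2 phenol, which is the only free hydroxyl in 24 and has one unsubstituted ortho position.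

Step 12
Reactants: 25 3-(methoxymethoxy)-4,5-bis[(methoxymethoxy)methyl]-2-(3-methylbut-2-en-1-yl)phenyl 2,4-bis(methoxymethoxy)-6-methylbenzoate
Product: 26 3-hydroxy-4,5-bis(hydroxymethyl)-2-(3-methylbut-2-en-1-yl)phenyl 2,4-dihydroxy-6-methylbenzoate (CNP0159803.0)
Conditions: Me3SiOTf, 2,2′-bipyridyl (both in excess), CH2Cl2–MeCN, 0 °C to rt; then H2O, rt
Reagents that add atoms: none
Why: The silyl triflate–bipyridyl pair is a known mild acetal cleavage that turns alkyl MOM ethers into pyridinium N,O-acetals and aryl MOM ethers into aryl silyl ethers under buffered aprotic conditions, and water then frees all five hydroxyls, avoiding the protic acid that could close the C6 phenol onto the prenyl alkene, ionise the C5 benzylic position or cleave the aryl ester.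

**Compound list**
1 | methyl 3-hydroxypropanoate | COC(=O)CCO | starting material
2 | methyl 3-(methoxymethoxy)propanoate | COCOCCC(=O)OC | intermediate
3 | sodium 3-(methoxymethoxy)propanoate | COCOCCC(=O)[O-].[Na+] | intermediate
4 | ethoxyacetylene (ethoxyethyne) | CCOC#C | starting material
5 | 3-(methoxymethoxy)propanoyl chloride (formed in the flask) | COCOCCC(=O)Cl | intermediate
6 | 3-(methoxymethoxy)prop-1-en-1-one, the alkylketene (formed in the flask) | COCOCC=C=O | intermediate
7 | rac-3-ethoxy-4-[(methoxymethoxy)methyl]cyclobut-2-en-1-one | CCOC1=CC(=O)C1COCOC | intermediate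
8 | tributyl[(methoxymethoxy)methyl]stannane | CCCC[Sn](CCCC)(CCCC)COCOC | starting material
9 | 3-ethoxy-1,4-bis[(methoxymethoxy)methyl]cyclobut-2-en-1-ol, mixture of diastereomers (formed in the flask) | CCOC1=CC(O)(COCOC)C1COCOC | intermediate
10 | rac-3,4-bis[(methoxymethoxy)methyl]cyclobut-2-en-1-one | O=C1C=C(COCOC)C1COCOC | intermediate
11 | ethyl 4-methylpent-3-enoate | CCOC(=O)CC=C(C)C | starting material
12 | lithium 1,1-dibromo-5-methylhexa-1,4-dien-2-olate (formed in the flask) | CC(C)=CCC([O-])=C(Br)Br.[Li+] | intermediate
13 | lithium 5-methylhex-4-en-1-yn-1-olate (formed in the flask) | CC(C)=CCC#C[O-].[Li+] | intermediate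
14 | triisopropyl[(5-methylhex-4-en-1-yn-1-yl)oxy]silane | CC(C)=CCC#CO[Si](C(C)C)(C(C)C)C(C)C | intermediate
15 | (3Z)-5-(methoxymethoxy)-3-[(methoxymethoxy)methyl]penta-1,3-dien-1-one, the vinylketene (formed in the flask) | O=C=C/C(COCOC)=C/COCOC | intermediate
16 | rac-4-[(2Z)-1,4-bis(methoxymethoxy)but-2-en-2-yl]-2-(3-methylbut-2-en-1-yl)-3-[(triisopropylsilyl)oxy]cyclobut-2-en-1-one (formed in the flask) | O=C1C(CC=C(C)C)=C(O[Si](C(C)C)(C(C)C)C(C)C)C1/C(COCOC)=C/COCOC | intermediate
17 | (3E,5Z)-7-(methoxymethoxy)-5-[(methoxymethoxy)methyl]-2-(3-methylbut-2-en-1-yl)-3-[(triisopropylsilyl)oxy]hepta-1,3,5-trien-1-one, the dienylketene (formed in the flask) | O=C=C(CC=C(C)C)/C(O[Si](C(C)C)(C(C)C)C(C)C)=C\C(COCOC)=C\COCOC | intermediate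
18 | rac-5,6-bis[(methoxymethoxy)methyl]-2-(3-methylbut-2-en-1-yl)-3-[(triisopropylsilyl)oxy]cyclohexa-2,4-dien-1-one (formed in the flask) | O=C1C(CC=C(C)C)=C(O[Si](C(C)C)(C(C)C)C(C)C)C=C(COCOC)C1COCOC | intermediate
19 | 5,6-bis[(methoxymethoxy)methyl]-2-(3-methylbut-2-en-1-yl)-3-[(triisopropylsilyl)oxy]phenol | CC(C)=CCc1c(O[Si](C(C)C)(C(C)C)C(C)C)cc(COCOC)c(COCOC)c1O | intermediate
20 | orsellinic acid (2,4-dihydroxy-6-methylbenzoic acid) | Cc1cc(O)cc(O)c1C(=O)O | starting material
21 | methoxymethyl 2,4-bis(methoxymethoxy)-6-methylbenzoate | COCOC(=O)c1c(C)cc(OCOC)cc1OCOC | intermediate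
22 | 2,4-bis(methoxymethoxy)-6-methylbenzoic acid | Cc1cc(OCOC)cc(OCOC)c1C(=O)O | intermediate
23 | triisopropyl{3-(methoxymethoxy)-4,5-bis[(methoxymethoxy)methyl]-2-(3-methylbut-2-en-1-yl)phenoxy}silane | CC(C)=CCc1c(O[Si](C(C)C)(C(C)C)C(C)C)cc(COCOC)c(COCOC)c1OCOC | intermediate
24 | 3-(methoxymethoxy)-4,5-bis[(methoxymethoxy)methyl]-2-(3-methylbut-2-en-1-yl)phenol | CC(C)=CCc1c(O)cc(COCOC)c(COCOC)c1OCOC | intermediate
25 | 3-(methoxymethoxy)-4,5-bis[(methoxymethoxy)methyl]-2-(3-methylbut-2-en-1-yl)phenyl 2,4-bis(methoxymethoxy)-6-methylbenzoate | CC(C)=CCc1c(OC(=O)c2c(C)cc(OCOC)cc2OCOC)cc(COCOC)c(COCOC)c1OCOC | intermediate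
26 | 3-hydroxy-4,5-bis(hydroxymethyl)-2-(3-methylbut-2-en-1-yl)phenyl 2,4-dihydroxy-6-methylbenzoate | CC(C)=CCc1c(OC(=O)c2c(C)cc(O)cc2O)cc(CO)c(CO)c1O | target

**Step count**
Total: 12 steps. Longest linear sequence: 9 steps (steps 1, 2, 3, 4, 6, 9, 10, 11, 12).

**Steps most likely to fail**

Step 3. β-Elimination of the methoxymethoxide from the acyl chloride enolate, dimerisation of the monoalkylketene, or attack of the acyl chloride on the acetal may outrun the cycloaddition. The fallback generates the same ketene 6 without base or acyl chloride. It sets out from ethoxyacetylene 4, used again as the ketenophile, and comes back to the route at cyclobutenone 7. Purchased tert-butoxyethyne is lithiated with n-BuLi and hydroxymethylated with paraformaldehyde to 3-(tert-butoxy)prop-2-yn-1-ol F1, which is capped with MOMCl and i-Pr2NEt to give 1-(tert-butoxy)-3-(methoxymethoxy)prop-1-yne F2. Warming F2 to about 80 °C in toluene in a closed vessel with excess 4 should release 2-methylpropene by a retro-ene reaction and deliver ketene 6 slowly, at low concentration. Ethyl ynol ether 4 is stable at this temperature and should intercept the ketene to give 7.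

Step 5. Deprotonation of the doubly activated C2 methylene of 11 by the lithium bases, with enolisation and migration of the alkene into conjugation, may compete with carbonyl addition of LiCHBr2. The fallback reaches the ynolate by oxidising an acetylide. It sets out from ester 11 and comes back at ynolate 13. Reduction with i-Bu2AlH at −78 °C should give 4-methylpent-3-enal F3, which is used at once in a Corey–Fuchs olefination (CBr4, PPh3, CH2Cl2, 0 °C) to give 1,1-dibromo-5-methylhexa-1,4-diene F4. Two equivalents of n-BuLi at −78 °C convert F4 into (5-methylhex-4-en-1-yn-1-yl)lithium F5. This is oxidised with lithium tert-butyl peroxide (LiOOt-Bu, from t-BuOOH and LiN(SiMe3)2; −78 to 0 °C) to ynolate 13, which is silylated as in step 5 to give 14.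

Step 12. Cleavage of five acetals on the complete molecule may stall at partly protected stages. During the aqueous stage the freed C6 phenol may also add to the prenyl alkene, the C5 benzylic position may ionise, or the aryl ester may hydrolyse. The fallback moves acetal cleavage to an earlier compound and ends with base-labile acyl groups. It sets out from phenol 19 and comes back at the target 26.
- The two benzylic MOM ethers of 19 (no ester present yet) are cleaved with Me3SiOTf and 2,2′-bipyridyl followed by water, to give 2,3-bis(hydroxymethyl)-6-(3-methylbut-2-en-1-yl)-5-[(triisopropylsilyl)oxy]phenol F6.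
- Acetylation (Ac2O, pyridine, DMAP) gives triacetate F7, and Bu4NF buffered with AcOH removes the silyl group to give the C2 phenol triacetate F8.
- In parallel, orsellinic acid 20 is acetylated (Ac2O, pyridine, aqueous work-up) to 2,4-diacetoxy-6-methylbenzoic acid F9 and converted with oxalyl chloride into 2,4-diacetoxy-6-methylbenzoyl chloride F10.
- Acylation of F8 with F10 in pyridine gives pentaacetate F11.
- Methanolysis with K2CO3 in MeOH at 0 °C should remove the five acetates and leave the di-ortho-substituted benzoate, giving 26.

**Further compounds**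
F1 | step 3 | 3-(tert-butoxy)prop-2-yn-1-ol | CC(C)(C)OC#CCO
F2 | step 3 | 1-(tert-butoxy)-3-(methoxymethoxy)prop-1-yne | COCOCC#COC(C)(C)C
F3 | step 5 | 4-methylpent-3-enal | CC(C)=CCC=O
F4 | step 5 | 1,1-dibromo-5-methylhexa-1,4-diene | CC(C)=CCC=C(Br)Br
F5 | step 5 | (5-methylhex-4-en-1-yn-1-yl)lithium | [Li]C#CCC=C(C)C
F6 | step 12 | 2,3-bis(hydroxymethyl)-6-(3-methylbut-2-en-1-yl)-5-[(triisopropylsilyl)oxy]phenol | CC(C)=CCc1c(O[Si](C(C)C)(C(C)C)C(C)C)cc(CO)c(CO)c1O
F7 | step 12 | [6-acetoxy-5-(3-methylbut-2-en-1-yl)-4-[(triisopropylsilyl)oxy]-1,2-phenylene]bis(methylene) diacetate | CC(C)=CCc1c(O[Si](C(C)C)(C(C)C)C(C)C)cc(COC(C)=O)c(COC(C)=O)c1OC(C)=O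
F8 | step 12 | [3-acetoxy-5-hydroxy-4-(3-methylbut-2-en-1-yl)-1,2-phenylene]bis(methylene) diacetate | CC(C)=CCc1c(O)cc(COC(C)=O)c(COC(C)=O)c1OC(C)=O
F9 | step 12 | 2,4-diacetoxy-6-methylbenzoic acid | Cc1cc(OC(C)=O)cc(OC(C)=O)c1C(=O)O
F10 | step 12 | 2,4-diacetoxy-6-methylbenzoyl chloride | Cc1cc(OC(C)=O)cc(OC(C)=O)c1C(=O)Cl
F11 | step 12 | 3-acetoxy-4,5-bis(acetoxymethyl)-2-(3-methylbut-2-en-1-yl)phenyl 2,4-diacetoxy-6-methylbenzoate | CC(C)=CCc1c(OC(=O)c2c(C)cc(OC(C)=O)cc2OC(C)=O)cc(COC(C)=O)c(COC(C)=O)c1OC(C)=O
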